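**Assumption:** the target SMILES has no stereocentres (irigenin is achiral), so "single enantiomer" needs no stereocontrol; the route only has to deliver the correct constitution (5,7,3'-OH; 6,4',5'-OMe).

## Retrosynthetic overview

1. Irigenin 12 comes from its tri-O-benzyl ether 11 by global hydrogenolysis; benzyl marks the three free OH groups and methyl the three OMe groups from the start.
2. The pyranone (C) ring of 11 is formed last, in one convergent [4+2] annulation of salicylaldehyde 6 (O1, C4, ring A) with N-tosyl triazole 10 (C2, C3, ring B). This is the proposed new Rh(III) step and forms C4–C3 and O1–C2.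
3. Aldehyde 6 comes from the mirror-symmetric phenol 5 by ortho-formylation; both ortho sites are equivalent, so no 6-OMe/8-OMe ambiguity can arise. Phenol 5 comes from methyl 3,5-dihydroxy-4-methoxybenzoate 1 via a Dakin-type oxidation.
4. Triazole 10 comes from alkyne 9 (CuAAC with TsN3), which comes from commercial 3-hydroxy-4,5-dimethoxybenzaldehyde 7 via aldehyde 8.
5. Ring order: rings A and B are purchased as benzenoids; ring C is built in step 9.

## Route

**Step 1**
Reactants: 1, methyl 3,5-dihydroxy-4-methoxybenzoate
Product: 2, methyl 3,5-bis(benzyloxy)-4-methoxybenzoate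
Conditions: BnBr (2.4 equiv), K2CO3, DMF, 60 °C
Reagents that add atoms: benzyl bromide, BrCc1ccccc1
Why: Williamson etherification of the two equivalent phenols; the ester and aryl OMe are inert.

**Step 2**
Reactants: 2, methyl 3,5-bis(benzyloxy)-4-methoxybenzoate
Product: 3, [3,5-bis(benzyloxy)-4-methoxyphenyl]methanol
Conditions: LiAlH4, THF, 0 °C → rt
Reagents that add atoms: none
Why: Standard hydride reduction of an aryl ester to the benzylic alcohol; benzyl and methyl ethers are untouched.

**Step 3**
Reactants: 3, [3,5-bis(benzyloxy)-4-methoxyphenyl]methanol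
Product: 4, 3,5-bis(benzyloxy)-4-methoxybenzaldehyde
Conditions: MnO2, CH2Cl2, rt
Reagents that add atoms: none
Why: Chemoselective MnO2 oxidation of a benzylic alcohol stops cleanly at the aldehyde.

**Step 4**
Reactants: 4, 3,5-bis(benzyloxy)-4-methoxybenzaldehyde
Product: 5, 3,5-bis(benzyloxy)-4-methoxyphenol
Conditions: mCPBA, CH2Cl2, 0 °C → rt; then K2CO3, MeOH, rt
Reagents that add atoms: mCPBA, OOC(=O)c1cccc(Cl)c1 (supplies the phenolic O)
Why: Dakin-type Baeyer–Villiger oxidation, in which the electron-rich trialkoxyaryl group migrates in preference to H (as with 3,4,5-trimethoxybenzaldehyde), followed by methanolysis of the aryl formate.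

**Step 5**
Reactants: 5, 3,5-bis(benzyloxy)-4-methoxyphenol
Product: 6, 4,6-bis(benzyloxy)-2-hydroxy-5-methoxybenzaldehyde
Conditions: POCl3, DMF, MeCN, 0 °C → rt; then aq NaOAc
Reagents that add atoms: DMF, CN(C)C=O (formyl carbon); water, O (formyl oxygen on hydrolysis)
Why: Vilsmeier–Haack formylation of a highly activated phenol whose para site is blocked and whose two ortho sites are symmetry-equivalent, so only one regioisomer is possible.

**Step 6**
Reactants: 7, 3-hydroxy-4,5-dimethoxybenzaldehyde
Product: 8, 3-(benzyloxy)-4,5-dimethoxybenzaldehyde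
Conditions: BnBr, K2CO3, DMF, rt
Reagents that add atoms: benzyl bromide, BrCc1ccccc1
Why: Williamson etherification of the single phenol; the aldehyde is inert.

**Step 7**
Reactants: 8, 3-(benzyloxy)-4,5-dimethoxybenzaldehyde
Product: 9, 1-(benzyloxy)-5-ethynyl-2,3-dimethoxybenzene
Conditions: Ohira–Bestmann reagent, K2CO3, MeOH, rt
Reagents that add atoms: dimethyl (1-diazo-2-oxopropyl)phosphonate, COP(=O)(OC)C(=[N+]=[N-])C(C)=O (supplies the terminal alkyne carbon)
Why: Seyferth–Gilbert (Ohira–Bestmann) homologation converts an aryl aldehyde to the terminal alkyne under mild base that tolerates all the ethers.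

**Step 8**
Reactants: 9, 1-(benzyloxy)-5-ethynyl-2,3-dimethoxybenzene
Product: 10, 4-[3-(benzyloxy)-4,5-dimethoxyphenyl]-1-tosyl-1H-1,2,3-triazole
Conditions: TsN3, CuTC (10 mol %), toluene, rt
Reagents that add atoms: tosyl azide, Cc1ccc(cc1)S(=O)(=O)N=[N+]=[N-]
Why: Copper(I) thiophene-2-carboxylate-catalysed azide–alkyne cycloaddition gives the 1,4-disubstituted N-sulfonyl triazole regiospecifically under anhydrous, base-free conditions.

**Step 9 (key step, new)**
Reactants: 6, 4,6-bis(benzyloxy)-2-hydroxy-5-methoxybenzaldehyde; 10, 4-[3-(benzyloxy)-4,5-dimethoxyphenyl]-1-tosyl-1H-1,2,3-triazole (1.3 equiv)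
Product: 11, 5,7-bis(benzyloxy)-3-[3-(benzyloxy)-4,5-dimethoxyphenyl]-6-methoxy-4H-chromen-4-one
Conditions: [Cp*RhCl2]2 (2.5 mol %), AgSbF6 (10 mol %), CsOAc (30 mol %), PivOH (1 equiv), 4 Å MS, DCE, 80 °C, Ar; then TsOH·H2O (20 mol %), 60 °C
Reagents that add atoms: none (all product atoms come from 6 and 10; N2 and TsNH2 are lost)
Why: Proposed new method: a Rh(III)-catalysed formyl C–H activation/α-imino-carbene [4+2] annulation, in which phenoxide-directed deprotonative metalation of the aldehyde C–H gives a five-membered acyl-rhodacycle, the triazole ring-opens to its α-diazo imine tautomer (Ar–C(=N2)–CH=NTs) and is captured as a Rh carbene with loss of N2, migratory insertion of the aryl-bearing carbene carbon into the Rh–acyl bond forms C4–C3 with the aryl group necessarily on C3, protodemetalation releases the (2-hydroxyaryl) β-(tosylamino)enone, and acid-promoted intramolecular O-addition/elimination of TsNH2 closes O1–C2; the closest known reactions are Rh(III)-catalysed annulations of salicylaldehydes with sulfoxonium ylides, diazo compounds or alkynes (which give 2-substituted chromones) and the Rh azavinyl-carbene chemistry of N-sulfonyl triazoles.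

**Step 10**
Reactants: 11, 5,7-bis(benzyloxy)-3-[3-(benzyloxy)-4,5-dimethoxyphenyl]-6-methoxy-4H-chromen-4-one
Product: 12, irigenin (5,7-dihydroxy-3-(3-hydroxy-4,5-dimethoxyphenyl)-6-methoxy-4H-chromen-4-one)
Conditions: H2 (1 atm), 10% Pd/C, EtOAc–MeOH, rt, monitored and stopped at full debenzylation
Reagents that add atoms: none
Why: Neutral catalytic hydrogenolysis removes the three aryl benzyl ethers, leaves the aryl methyl ethers alone, and avoids the strong acid that would trigger Wessely–Moser 6-OMe/8-OMe scrambling.

## Compound list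

1 | methyl 3,5-dihydroxy-4-methoxybenzoate | COC(=O)c1cc(O)c(OC)c(O)c1 | starting material
2 | methyl 3,5-bis(benzyloxy)-4-methoxybenzoate | COC(=O)c1cc(OCc2ccccc2)c(OC)c(OCc2ccccc2)c1 | intermediate
3 | [3,5-bis(benzyloxy)-4-methoxyphenyl]methanol | OCc1cc(OCc2ccccc2)c(OC)c(OCc2ccccc2)c1 | intermediate
4 | 3,5-bis(benzyloxy)-4-methoxybenzaldehyde | O=Cc1cc(OCc2ccccc2)c(OC)c(OCc2ccccc2)c1 | intermediate
5 | 3,5-bis(benzyloxy)-4-methoxyphenol | Oc1cc(OCc2ccccc2)c(OC)c(OCc2ccccc2)c1 | intermediate
6 | 4,6-bis(benzyloxy)-2-hydroxy-5-methoxybenzaldehyde | O=Cc1c(O)cc(OCc2ccccc2)c(OC)c1OCc1ccccc1 | intermediate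
7 | 3-hydroxy-4,5-dimethoxybenzaldehyde | COc1cc(C=O)cc(O)c1OC | starting material
8 | 3-(benzyloxy)-4,5-dimethoxybenzaldehyde | COc1cc(C=O)cc(OCc2ccccc2)c1OC | intermediate
9 | 1-(benzyloxy)-5-ethynyl-2,3-dimethoxybenzene | C#Cc1cc(OC)c(OC)c(OCc2ccccc2)c1 | intermediate
10 | 4-[3-(benzyloxy)-4,5-dimethoxyphenyl]-1-tosyl-1H-1,2,3-triazole | COc1cc(-c2cn(S(=O)(=O)c3ccc(C)cc3)nn2)cc(OCc2ccccc2)c1OC | intermediate
11 | 5,7-bis(benzyloxy)-3-[3-(benzyloxy)-4,5-dimethoxyphenyl]-6-methoxy-4H-chromen-4-one | COc1cc(-c2coc3cc(OCc4ccccc4)c(OC)c(OCc4ccccc4)c3c2=O)cc(OCc2ccccc2)c1OC | intermediate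
12 | irigenin | COc1cc(-c2coc3cc(O)c(OC)c(O)c3c2=O)cc(O)c1OC | target

## Summary

Total step count: 10.
Longest linear sequence: 7 steps (steps 1, 2, 3, 4, 5, 9, 10); the B-ring branch (steps 6–8) is 3 steps.

Three steps most likely to fail:

1. **Step 9 (proposed new annulation).** Risks are competing phenol O–H insertion of the azavinyl carbene, slow formyl C–H activation next to the 6-OBn group, and triazole hydrolysis. Fallback (known chemistry): convert 6 to the 2-hydroxyacetophenone (MeMgBr, then MnO2), form the enaminone with DMF–DMA, cyclise with I2 to the 3-iodochromone, and install ring B by Suzuki–Miyaura coupling with the 3-(benzyloxy)-4,5-dimethoxyphenyl pinacol boronate (from 8 by Dakin oxidation, triflation and Miyaura borylation) to give 11.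
2. **Step 5 (formylation at an ortho site flanked by OH and OBn).** Risks are O-formylation or sluggish C-formylation. Fallback: switch from electrophilic formylation to a halogen–metal exchange sequence: ortho-bromination of 5 (NBS), MOM protection of the phenol, Br/Li exchange (n-BuLi, −78 °C) with DMF quench, then mild acidic MOM removal to give 6.
3. **Step 10 (global hydrogenolysis).** Risks are partial reduction of the chromone C2=C3 bond or incomplete cleavage. Fallback: non-reductive Lewis-acid debenzylation with BCl3/pentamethylbenzene in CH2Cl2 at −78 °C, which leaves the enone untouched and is cold enough to spare the 6-OMe group.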